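Add up Thursday's reading at 30.0 h: substrate 78.6% and target 17.0% leave 4.40% of the charge unaccounted for.

| flask | substrate | reagent in the second phase | temperature | remark | time | volume of the second phase over the first |
|---|---|---|---|---|---|---|
| Thursday's | 0.050 M (fed, over 8.0 h) | 0.046 M | 84 °C | run made earlier |  |  |
| Sunday's | 0.050 M (fed, over 8.0 h) | 0.066 M | 114 °C | run made earlier |  |  |
| Friday's | 0.13 M (fed, over 8.0 h) | 0.055 M | 84 °C | run made earlier |  |  |
| ash | 0.050 M (fed, over 8.0 h) | 0.0800 M | 70 °C |  | 30 h | 0.25 |
| cedar | 0.050 M (fed, over 8.0 h) | 0.0550 M | 70 °C |  | 30 h | 0.25 |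
| oak | 0.050 M (fed, over 8.0 h) | 0.0550 M | 110 °C |  | 30 h | 0.25 |
| birch | 0.20 M (fed, over 8.0 h) | 0.0550 M | 125 °C |  | 30 h | 0.25 |
| larch | 0.050 M (fed, over 8.0 h) | 0.0800 M | 80 °C |  | 30 h | 0.25 |
| elm | 0.050 M (fed, over 5.0 h) | 0.0550 M | 90 °C |  | 30 h | 0.25 |

| run | time / h | target / % | substrate / % |
|---|---|---|---|
| Thursday's | 10.0 | 7.0 | 92.6 |
| Thursday's | 30.0 | 17.0 | 78.6 |
| Thursday's | 60.0 | 19.0 | 68.4 |
| Thursday's | 72.0 | 18.3 | 66.2 |
| Thursday's | 120 | 15.1 | 61.1 |
| Sunday's | 6.00 | 5.2 | 64.3 |
| Sunday's | 12.0 | 6.2 | 78.2 |
| Sunday's | 20.0 | 4.6 | 69.7 |
| Sunday's | 25.0 | 4.1 | 65.4 |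
| Sunday's | 30.0 | 3.3 | 63.3 |
| Friday's | 10.0 | 8.3 | 91.7 |
| Friday's | 30.0 | 14.9 | 80.0 |
| Friday's | 60.0 | 17.1 | 75.8 |
| Friday's | 72.0 | 14.6 | 75.1 |
| Friday's | 120 | 12.5 | 75.8 |

(scatter of a reading: 0.5 percentage points)

* all flasks from highest to lowest amount of target, in percent of the substrate charged, at 30 h (ash / cedar / oak / birch / larch / elm)
* the amount of target, in percent of the substrate charged of the flask you put first, at 30 h
* the amount of target, in percent of the substrate charged of the flask you put last, at 30 h

- in the second phase: reagent in the second phase; everything else is in the first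
- charges count per volume of the first phase; a concentration in a rate is the amount of a species over the volume of its own phase; every rate counts per litre of the first phase
- the earlier runs were read with a standard deviation of 0.5 percentage points
- the earlier runs hold the two phases in the same ratio of volumes as the flask asked about
- percentages count the whole charge, also what has not yet gone in
- a reading or a percentage of target counts all its forms, free or not

Take that leftover as target that has gone further. Trapezoids under Thursday's target curve give a holding time τ, the area up to 30.0 h over the final height, of 16.2 h. Divide the leftover by τ, by that height and by the reagent charge c, and you get 0.348 L mol⁻¹ h⁻¹. Call this σ, the loss constant: the share of standing target lost per hour per mol/L of reagent charged, so that σc is a pseudo-first-order constant.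

Object at once: two readings with their scatter make that leftover shaky. So repeat it on Thursday's next window, from 30.0 h to 60.0 h, which gives 0.330 L mol⁻¹ h⁻¹. On Thursday it holds.

Now heat. Sunday's window from 12.0 h to 30.0 h gives 3.15 L mol⁻¹ h⁻¹, a factor 9.07 over the span between the two temperatures. Assume a plain exponential in temperature across it, and carry it past both ends of that span at your own risk.

Pick larch for first place: its reagent charge 0.0800 M matches ash's and stands above the 0.0550 M of the other flasks, and it is warmer than ash. Early use of substrate per hour of exposure and per reagent charge reads 0.268 L mol⁻¹ h⁻¹ on Thursday and 0.721 L mol⁻¹ h⁻¹ on Sunday. Scale Thursday's logarithm of substrate by charge and temperature, a factor 1.52. By this reckoning larch keeps 69.3% of its substrate at 30 h and has used 30.7%.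

First answer: all of that stands as target. Wrong, since larch's loss number στc, with Thursday's τ, comes to 0.335. Charge the loss on the first answer and target drops to 20.4%. But that overcharges, so put the lower target back: 23.9%. The rounds close on 23.0%, and I commit to that.

Birch sits at the other end. Its target half-life at full reagent charge, with σ carried past Sunday's temperature, reckons to 1.78 h. Yet its reagent is only a quarter of its substrate, so that figure will stretch. Sunday's run, cooler, still read 3.3% at 30.0 h; put birch last, near 1%.

The forecast gives larch > ash > elm > cedar > oak > birch, with 27% (22% to 32%) on top and 0.2% (0.02% to 1%) at the bottom, and notes “Ash versus elm is close”.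

The flasks give larch > elm > ash > cedar > oak > birch, with 21.1% on top and 0.755% at the bottom.

    reagent in the reaction phase ⇌ reagent in the second phase, rate k1*([reagent in the reaction phase] - [reagent in the second phase]/K1) per volume of the first phase (partition coefficient = 3.00, kL = 0.400 h⁻¹)
    substrate + reagent in the reaction phase ⇌ target (K = 4.70 L mol⁻¹, k = 3.60 L mol⁻¹ h⁻¹, Ea = 85.0 kJ mol⁻¹, ΔH = −90.0 kJ mol⁻¹)
    reagent in the reaction phase + target → over-reacted product (k = 6.00 L mol⁻¹ h⁻¹, Ea = 92.0 kJ mol⁻¹)
    reagent in the reaction phase + target → over-reaction product (k = 1.40 L mol⁻¹ h⁻¹, Ea = 93.0 kJ mol⁻¹)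
    crystals ⇌ target, rate k5*(cs5 - [target]) while solid is left; crystals form when [target] > cs5 (solubility = 26.0 mM, k = 13.0 h⁻¹)
    (constants at 110 °C)

In larch at 30.0 h the step from substrate to target relaxes, both ways together, with a half-life of 20.8 h, shorter than the 54 h of its forward rate alone, while over-reacted and over-reaction product stand at 0.402 of larch's target against my loss number 0.335. Carried to ash, colder, σ gives a loss number of 0.161; ash's actual use of substrate, 16.1%, goes in on both sides, so what is tried here is the split, and it leaves 13.9% of target against 13.9%.

The runs stem from a simulated flask for substances that don't exist; the scatter is artificial.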